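## Structural features

- Target 22 is a 2-hydroxy-5-methoxy-1,4-benzoquinone. Its C1' is joined through one methylene (C11) to the quaternary C9 of a bicyclic sesquiterpene unit. Ring A (C1–C5, C10) carries the C4 gem-dimethyl group; ring B (C5–C10) carries the C5=C6 alkene and the methyl groups on C8 and C9.
- Three stereocentres stand side by side: C8 (S), C9 (R) and C10 (S). The C8 and C9 methyl groups are cis; H10 is anti to the C9 methyl and syn to C11.
- The hydroxyquinone is a vinylogous acid that tolerates neither organolithium reagents, palladium hydrides nor hydrogenation, so it is carried as a tetramethoxyarene until the end.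
- The C5=C6 alkene flanks the C10–H bond. Acid can move it to C5=C10 and erase C10, and in open-chain precursors C10–H is doubly allylic.
- The real difficulty is the all-carbon quaternary C9, wedged between two tertiary stereocentres and bonded to a neopentyl benzylic methylene, in a hydrocarbon decalin with no heteroatom handle.
- The key step uses the fact that C9 bears no hydrogen and C11 carries only the arene. A C9=C11 styrene can accept a C8 vinyl group, closing ring B at C8–C9, and the C11–palladium bond left behind cannot β-eliminate and is simply reduced.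
- C8 leaves that step as an exocyclic methylene, the direct precursor of the C8 methyl. The C5=C6 alkene, with E geometry, is the rigid part of the tether.

## Logic of the disconnections

**22 ⇒ 21 ⇒ 20.** The O–H on C2' is returned to O–CH3, and the C3' and C6' carbonyls are returned to aryl C–OCH3 bonds. The four methyl ethers of 20 are inert to every earlier reagent. 20 is symmetric about the C1'–C4' axis, so either para pair of ethers leads to the same quinone 21 and the oxidation raises no regiochemical question. The demand falls on the last step: hydroxide must distinguish C2' from C5' in 21, and only the C11 substituent next to C2' makes the two vinylogous esters different.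

**20 ⇒ 19.** H2 is removed across C8 and its methyl carbon, giving the exocyclic methylene. This alkene is exactly what a C8 vinyl–metal cyclisation leaves, and removing the C8 stereocentre leaves only C9 and C10. Forward, hydrogen must arrive anti to the axial C9 methyl and must not touch C5=C6.

**19 ⇒ 18.** C8–C9 (ring B) is cut, together with the C11–H bond that replaces palladium. The quaternary centre and ring B vanish, and 18 is a monocyclic ring A triene with one stereocentre, C10. Forward, the step needs 6-exo closure with C11 ending syn to H10, and hydride capture after the cyclisation, not before it.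

A check of 18 and 19 against 22 shows the C10 configuration and both alkene geometries to be mutually consistent, so no structure needs changing. One point of the stereochemical reasoning is tightened:
- In the E-styrene the group on C11 cis to C10 is only hydrogen, so allylic 1,3-strain by itself is a weak bias.
- C9 is better regarded as fixed by the ring A chair that closure demands, together with the coplanar syn-insertion geometry.
- The E geometry is kept by design, since an aryl group cis to C10 would run into C1 in that transition state.

**18 ⇒ 17 ⇒ 14 + 16 (16 ⇐ 15).** Water is added back across C9=C11 with OH on C11, then C11–C1' is cut. The benzylic C11–O bond of 17 ionises readily and H9 is its only β-hydrogen, so the alkene position is unambiguous. The arene separates as 16, which comes from 15 by deprotonation, and the route becomes convergent. Forward, addition to 14 must outrun enolisation, and the dehydration must avoid acid strong enough to move C5=C6.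

**14 ⇒ 13 ⇒ 10.** C9–C10 is cut with O–C6 reconnected (retro [3,3]), and C11 goes from aldehyde to ester level. The array C11(=O)–C9–C10–C5=C6 is the retron of an ester enolate Claisen rearrangement. The C10 stereocentre and the E-alkene are both traced to one carbinol centre, C6 of 10, and the configuration at C9 does not matter because C9 becomes sp2. Forward, C7 must sit on the C10 side of the allyl unit in the transition state. With that geometry the target's C10 configuration requires R at C6. The vinyl bromide must survive the amide base.

**10 ⇒ 8 + 9; 8 ⇒ 4 + 6 (6 ⇐ 5).** The acyl–O bond is cut, then C6–C7. This leaves an achiral aldehyde and a 2-bromoallyl nucleophile that already carries the halide for the key step. Forward, the allyl group must be delivered to the re face of 4.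

**4 ⇒ 3 ⇒ 2 ⇒ 1.** C5–C6 is cut (formyl carbon from a formamide), and the C5=C10 alkene is traced to the ketone through its sulfonylhydrazone. Only one α-methylene is present in 1, so the alkene can form in one direction only.

## Other disconnections considered

**Alternative 1: enzymatic bicyclisation.**
- Cut: C4–C5 and C9–C10 together (and C8–O), unravelling both rings to the open-chain farnesyl arene A1, which would come from 16 by farnesylation.
- Forward key step: squalene–hopene cyclase protonates C3=C4 of A1, closes rings A and B in the drimane sense, and water captures the C8 cation to give A2.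
- In its favour: one step builds both rings as a single enantiomer. A later cationic cascade from A2 (H9 to C8, C10 methyl to C9, H5 to C10, loss of H6) would relay the configurations of C8, C9 and C10 by suprafacial shifts. On step economy this is clearly better than the chosen plan (about five steps against thirteen), and on the internal logic of relative configuration it is at least its equal.
- Against it here: A2 is a drimane, not the target skeleton. The cascade has no built-in stop at C5=C6: proton loss from the C10 cation (C5=C10 or C1=C10), a further methyl shift from C4, or capture of a cation by the electron-rich arene are all open, and the C5=C6 alkene is itself labile under the acid needed. Acceptance of the bulky tetramethoxyaryl head group by the enzyme is also uncertain.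
- Comparison: the chosen plan is longer but places the alkene and each stereocentre by a separate, controllable event.

**Alternative 2: Ireland–Claisen ring contraction of a lactone.**
- Cut: C9–C10 with O–C6 reconnected, leading to δ-lactone A3 (C9 as α-carbon, C6 as the alkoxy carbon bearing the ring A cyclohexenyl group, C8 methyl trans to it).
- Forward key step: the silyl ketene acetal of A3 rearranges through a boat, forming C9–C10, closing ring B with the C5=C6 alkene and giving acid A4.
- In its favour: it is metal-free, it forms the quaternary C9 and C10 in one pericyclic event, and C8 is already set before ring closure. It therefore avoids the facial question of the hydrogenation, a point on which it is better. On C10 it is the equal of the chosen plan, since both transfer chirality from C6 through the same allyl geometry.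
- Against it here: A4 carries a carboxyl where 22 needs a methyl. Taking a neopentyl acid down to CH3 next to C5=C6 costs three or four steps at the most hindered carbon. A fully substituted ketene acetal must bond to a ring alkene carbon through a strained boat. A3 needs two stereocentres and a C9 alkylation, where the chosen route needs one carbinol centre.
- Comparison: mechanistically it is the same bond as step 6 of the chosen plan, but it asks much more of that bond, and the step economy is worse overall.

**Alternative 3: Moore rearrangement.**
- Cut: C5'–C6' of the quinone, leading to cyclobutenone A5.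
- Forward key step: thermolysis of A5 opens the four-membered ring to a vinylketene, whose ketene carbon bonds to the distal alkyne carbon to give the C2' isopropyl ether A6. One dealkylation would then give 22.
- In its favour: the positions of the hydroxyl and the methoxyl are fixed by construction. This is better than the chosen plan, which relies on a selective hydrolysis of 21.
- Against it here: it leaves the hard part untouched, namely the decalin with C8, C9 and C10. A5 also needs a neopentyl C11 carbanion of the finished decalin, so the arene that activates C9=C11 and stabilises the C11–palladium bond in the chosen key step would no longer be available. The two ideas do not simply add.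
- Comparison: it needs about four operations on the quinone against two, so it is worse on step economy; it is superior only on quinone regiochemistry.

Key step: step 10

Assumption: the (4R,5R) diazaborolidine controller is taken to deliver the 2-bromoallyl group to the re face of 4, as in its additions to conjugated aldehydes; if an MTPA ester analysis of 8 showed the opposite sense, the (4S,5S) controller would be used with no other change.

## Route

Step 1
Reactants: 1 2,2-dimethylcyclohexanone
Product: 2 N'-(2,2-dimethylcyclohexylidene)-2,4,6-tri(propan-2-yl)benzenesulfonohydrazide (E about C=N)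
Conditions: TrisNHNH2, HCl (cat.), MeOH, rt
Reagents that add atoms: 2,4,6-tri(propan-2-yl)benzenesulfonohydrazide, CC(C)c1cc(C(C)C)c(S(=O)(=O)NN)c(C(C)C)c1
Why: Acid-catalysed hydrazone condensation. The sulfonamide nitrogen settles anti to the quaternary carbon, that is syn to the only α-methylene, which is the geometry the next step needs.

Step 2
Reactants: 2 N'-(2,2-dimethylcyclohexylidene)-2,4,6-tri(propan-2-yl)benzenesulfonohydrazide
Product: 4 6,6-dimethylcyclohex-1-ene-1-carbaldehyde, via vinyllithium 3 (not isolated)
Conditions: n-BuLi (2.2 equiv), TMEDA, THF/hexane, −78 → 0 °C; DMF, −78 °C → rt; H2O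
Reagents that add atoms: N,N-dimethylformamide, CN(C)C=O
Why: Shapiro reaction: the dianion loses sulfinate and N2 to give vinyllithium 3, whose double bond can only lie away from the quaternary carbon. Formylation of 3 with DMF then gives the enal.

Step 3
Reactants: 5 2,3-dibromoprop-1-ene
Product: 6 tributyl(2-bromoprop-2-en-1-yl)stannane
Conditions: Bu3SnH, LiN(iPr)2, THF, 0 °C; then 5, −78 °C → rt
Reagents that add atoms: tributyltin hydride, CCCC[SnH](CCCC)CCCC
Why: The stannyl anion displaces the allylic bromide (direct or allylic attack gives the same product by symmetry). The vinylic bromide is not displaced.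

Step 4
Reactants: 4 6,6-dimethylcyclohex-1-ene-1-carbaldehyde, 6 tributyl(2-bromoprop-2-en-1-yl)stannane
Product: 8 (1R)-3-bromo-1-(6,6-dimethylcyclohex-1-en-1-yl)but-3-en-1-ol, via 2-bromoallylborane 7 (not isolated)
Conditions: (4R,5R)-2-bromo-4,5-diphenyl-1,3-bis(4-methylbenzenesulfonyl)-1,3,2-diazaborolidine (1.1 equiv), 6, CH2Cl2, rt, 20 h; then 4, −78 °C; H2O
Reagents that add atoms: none
Why: Enantioselective allylboration: tin-to-boron transmetallation gives 7, which adds through a closed chair transition state with the cyclohexenyl group equatorial. The C2-symmetric sulfonamide controller should direct the allyl group to the re face, which sets C6 as R.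

Step 5
Reactants: 8 (1R)-3-bromo-1-(6,6-dimethylcyclohex-1-en-1-yl)but-3-en-1-ol, 9 propanoyl chloride
Product: 10 (1R)-3-bromo-1-(6,6-dimethylcyclohex-1-en-1-yl)but-3-en-1-yl propanoate
Conditions: EtCOCl, pyridine, DMAP (cat.), CH2Cl2, 0 °C → rt
Reagents that add atoms: none
Why: O-acylation under basic conditions. The allylic C6–O bond is not ionised, so its configuration is kept.

Step 6
Reactants: 10 (1R)-3-bromo-1-(6,6-dimethylcyclohex-1-en-1-yl)but-3-en-1-yl propanoate
Product: 13 2-[(1S,2E)-2-(3-bromobut-3-en-1-ylidene)-3,3-dimethylcyclohexyl]propan-1-ol (both C9 epimers), via silyl ketene acetal 11 (not isolated), via trimethylsilyl ester 12 (not isolated)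
Conditions: LiN(iPr)2, THF, −78 °C; Me3SiCl/Et3N, −78 °C → rt, then 50 °C; LiAlH4, 0 °C; H2O
Reagents that add atoms: none
Why: Ireland–Claisen rearrangement: in the suprafacial [3,3] shift C7 should take the C10 side of the allyl unit to avoid the C4 gem-dimethyl group, which gives the E C5=C6 alkene. With C6 R, C9 is then delivered to the face of C10 that makes it S. The silyl ester 12 is reduced in the same flask; the C9 configuration is irrelevant because C9 later becomes sp2.

Step 7
Reactants: 13 2-[(1S,2E)-2-(3-bromobut-3-en-1-ylidene)-3,3-dimethylcyclohexyl]propan-1-ol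
Product: 14 2-[(1S,2E)-2-(3-bromobut-3-en-1-ylidene)-3,3-dimethylcyclohexyl]propanal (both C9 epimers)
Conditions: Dess–Martin periodinane, NaHCO3, CH2Cl2, 0 °C → rt
Reagents that add atoms: none
Why: Buffered hypervalent iodine oxidation of a primary alcohol. It touches neither the skipped diene nor the vinyl bromide, and epimerisation at C9 would be harmless.

Step 8
Reactants: 15 1,2,4,5-tetramethoxybenzene, 14 2-[(1S,2E)-2-(3-bromobut-3-en-1-ylidene)-3,3-dimethylcyclohexyl]propanal
Product: 17 2-[(1S,2E)-2-(3-bromobut-3-en-1-ylidene)-3,3-dimethylcyclohexyl]-1-(2,3,5,6-tetramethoxyphenyl)propan-1-ol (mixture of diastereomers at C9 and C11), via aryllithium 16 (not isolated)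
Conditions: 15 (1.3 equiv), n-BuLi (1.2 equiv), TMEDA, THF, 0 °C; then 14, −78 → −20 °C; H2O
Reagents that add atoms: none
Why: Directed ortho-lithiation between two methoxy groups gives 16, which adds 1,2 to the aldehyde at −78 °C faster than it enolises it or exchanges with the vinyl bromide. n-BuLi is kept below 15 so that none is left over; the new C11 centre need not be controlled.

Step 9
Reactants: 17 2-[(1S,2E)-2-(3-bromobut-3-en-1-ylidene)-3,3-dimethylcyclohexyl]-1-(2,3,5,6-tetramethoxyphenyl)propan-1-ol
Product: 18 3-{(1E)-2-[(1S,2E)-2-(3-bromobut-3-en-1-ylidene)-3,3-dimethylcyclohexyl]prop-1-en-1-yl}-1,2,4,5-tetramethoxybenzene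
Conditions: Burgess reagent, PhMe, 50 °C
Reagents that add atoms: none
Why: Dehydration through the sulfamate ester: H9 is the only β-hydrogen of C11, so only the C9=C11 alkene can form. The di-ortho-methoxy benzylic centre ionises within the ion pair, so every diastereomer of 17 should converge on the E isomer (aryl cis to the small methyl), and the non-acidic medium leaves C5=C6 and C10 alone. Any minor Z isomer would be removed by chromatography.

Step 10
Reactants: 18 3-{(1E)-2-[(1S,2E)-2-(3-bromobut-3-en-1-ylidene)-3,3-dimethylcyclohexyl]prop-1-en-1-yl}-1,2,4,5-tetramethoxybenzene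
Product: 19 1,2,4,5-tetramethoxy-3-{[(1S,8aS)-1,5,5-trimethyl-2-methylidene-1,2,3,5,6,7,8,8a-octahydronaphthalen-1-yl]methyl}benzene
Conditions: Pd(OAc)2 (10 mol%), PPh3 (25 mol%), HCO2Na (3 equiv), Bu4NCl, degassed DMF, 80 °C
Reagents that add atoms: none
Why: Pd(OAc)2 and PPh3 give zerovalent palladium, which inserts into the C8–Br bond to form a vinylpalladium bromide (divalent palladium). Syn carbopalladation of C9=C11 then forms C8–C9 and closes ring B in the 6-exo-trig mode; exo closure should beat 7-endo because the carbon group goes to the alkene carbon remote from the arene and palladium to the benzylic carbon. The C11–palladium species (divalent palladium) is neopentyl and benzylic with no β-hydrogen, so it waits until formate replaces bromide, CO2 is lost and C–H reductive elimination gives the C11 methylene and returns zerovalent palladium. The closest known reaction type is the cyclisation–hydride capture (reductive Heck) of 2-bromo-1,6-dienes with sodium formate. The new stereocentre C9 is controlled by C10 and the tether: closure is possible only from the ring A chair with C9 equatorial and H10 axial, so C8 approaches C9 gauche to H10 and anti to C1. Syn insertion keeps palladium, C8, C9 and C11 coplanar, which places C11 pseudo-equatorial on the open H10 side and the C9 methyl pseudo-axial; C11 therefore ends syn to H10 and the methyl anti, as in 22. The step needs cyclisation to outrun formate reduction of the vinylpalladium, and hydride capture to outrun 3-exo return of the C11–palladium bond onto the new C8 methylene. The E C5=C6 geometry, which holds C8 beside C9, and the excess of formate are what should secure these. The doubly allylic C10–H is protected by the absence of any amine or stronger base.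

Step 11
Reactants: 19 1,2,4,5-tetramethoxy-3-{[(1S,8aS)-1,5,5-trimethyl-2-methylidene-1,2,3,5,6,7,8,8a-octahydronaphthalen-1-yl]methyl}benzene
Product: 20 1,2,4,5-tetramethoxy-3-{[(1R,2S,8aS)-1,2,5,5-tetramethyl-1,2,3,5,6,7,8,8a-octahydronaphthalen-1-yl]methyl}benzene
Conditions: H2 (1–3 atm), RhCl(PPh3)3 (10 mol%), PhMe, rt
Reagents that add atoms: none
Why: Homogeneous hydrogenation with this catalyst reduces a 1,1-disubstituted alkene much faster than the hindered trisubstituted C5=C6. Hydrogen should add to the face of C8 anti to the adjacent axial C9 methyl, so H8 ends syn to H10 and the two methyl groups cis (C8 S).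

Step 12
Reactants: 20 1,2,4,5-tetramethoxy-3-{[(1R,2S,8aS)-1,2,5,5-tetramethyl-1,2,3,5,6,7,8,8a-octahydronaphthalen-1-yl]methyl}benzene
Product: 21 2,5-dimethoxy-3-{[(1R,2S,8aS)-1,2,5,5-tetramethyl-1,2,3,5,6,7,8,8a-octahydronaphthalen-1-yl]methyl}cyclohexa-2,5-diene-1,4-dione
Conditions: (NH4)2Ce(NO3)6 (2.5 equiv), MeCN/H2O, 0 °C
Reagents that add atoms: water, O
Why: Oxidative demethylation of a para-dimethoxyarene: the arene radical cation is attacked by water at the ipso carbons and loses methanol. Both para pairs give the same quinone because 20 is symmetric about the C1'–C4' axis, and the isolated alkene should survive short exposure at 0 °C.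

Step 13
Reactants: 21 2,5-dimethoxy-3-{[(1R,2S,8aS)-1,2,5,5-tetramethyl-1,2,3,5,6,7,8,8a-octahydronaphthalen-1-yl]methyl}cyclohexa-2,5-diene-1,4-dione
Product: 22 2-hydroxy-5-methoxy-3-{[(1R,2S,8aS)-1,2,5,5-tetramethyl-1,2,3,5,6,7,8,8a-octahydronaphthalen-1-yl]methyl}cyclohexa-2,5-diene-1,4-dione
Conditions: KOH, MeOH/H2O, rt; then 1 M HCl
Reagents that add atoms: potassium hydroxide, [K+].[OH-]
Why: Addition–elimination at a vinylogous ester: the C2' methoxy group, squeezed between C11 and a carbonyl, is twisted out of conjugation, so C2' should be the more electrophilic of the two ether carbons. The hydroxyquinone formed is ionised at once, which should stop a second hydrolysis.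

## Compound list

1 | 2,2-dimethylcyclohexanone | CC1(C)CCCCC1=O | starting material
2 | N'-(2,2-dimethylcyclohexylidene)-2,4,6-tri(propan-2-yl)benzenesulfonohydrazide (E) | CC1(C)CCCC/C1=N\NS(=O)(=O)c2c(C(C)C)cc(C(C)C)cc2C(C)C | intermediate
3 | (6,6-dimethylcyclohex-1-en-1-yl)lithium (not isolated) | [Li]C1=CCCCC1(C)C | intermediate
4 | 6,6-dimethylcyclohex-1-ene-1-carbaldehyde | O=CC1=CCCCC1(C)C | intermediate
5 | 2,3-dibromoprop-1-ene | C=C(Br)CBr | starting material
6 | tributyl(2-bromoprop-2-en-1-yl)stannane | C=C(Br)C[Sn](CCCC)(CCCC)CCCC | intermediate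
7 | (4R,5R)-2-(2-bromoprop-2-en-1-yl)-4,5-diphenyl-1,3-bis(4-methylbenzenesulfonyl)-1,3,2-diazaborolidine (not isolated) | C=C(Br)CB1N(S(=O)(=O)c2ccc(C)cc2)[C@H](c2ccccc2)[C@@H](c2ccccc2)N1S(=O)(=O)c3ccc(C)cc3 | intermediate
8 | (1R)-3-bromo-1-(6,6-dimethylcyclohex-1-en-1-yl)but-3-en-1-ol | O[C@H](CC(Br)=C)C1=CCCCC1(C)C | intermediate
9 | propanoyl chloride | CCC(=O)Cl | starting material
10 | (1R)-3-bromo-1-(6,6-dimethylcyclohex-1-en-1-yl)but-3-en-1-yl propanoate | CCC(=O)O[C@H](CC(Br)=C)C1=CCCCC1(C)C | intermediate
11 | [(1E)-1-{[(1R)-3-bromo-1-(6,6-dimethylcyclohex-1-en-1-yl)but-3-en-1-yl]oxy}prop-1-en-1-yl]oxy(trimethyl)silane (not isolated) | C/C=C(/O[Si](C)(C)C)O[C@H](CC(Br)=C)C1=CCCCC1(C)C | intermediate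
12 | trimethylsilyl 2-[(1S,2E)-2-(3-bromobut-3-en-1-ylidene)-3,3-dimethylcyclohexyl]propanoate (C9 epimers, not isolated) | CC(C(=O)O[Si](C)(C)C)[C@@H]1CCCC(C)(C)/C1=C/CC(Br)=C | intermediate
13 | 2-[(1S,2E)-2-(3-bromobut-3-en-1-ylidene)-3,3-dimethylcyclohexyl]propan-1-ol (C9 epimers) | CC(CO)[C@@H]1CCCC(C)(C)/C1=C/CC(Br)=C | intermediate
14 | 2-[(1S,2E)-2-(3-bromobut-3-en-1-ylidene)-3,3-dimethylcyclohexyl]propanal (C9 epimers) | CC(C=O)[C@@H]1CCCC(C)(C)/C1=C/CC(Br)=C | intermediate
15 | 1,2,4,5-tetramethoxybenzene | COc1cc(OC)c(OC)cc1OC | starting material
16 | (2,3,5,6-tetramethoxyphenyl)lithium (not isolated) | [Li]c1c(OC)c(OC)cc(OC)c1OC | intermediate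
17 | 2-[(1S,2E)-2-(3-bromobut-3-en-1-ylidene)-3,3-dimethylcyclohexyl]-1-(2,3,5,6-tetramethoxyphenyl)propan-1-ol (C9 and C11 diastereomers) | COc1cc(OC)c(OC)c(C(O)C(C)[C@@H]2CCCC(C)(C)/C2=C/CC(Br)=C)c1OC | intermediate
18 | 3-{(1E)-2-[(1S,2E)-2-(3-bromobut-3-en-1-ylidene)-3,3-dimethylcyclohexyl]prop-1-en-1-yl}-1,2,4,5-tetramethoxybenzene | COc1cc(OC)c(OC)c(/C=C(\C)[C@@H]2CCCC(C)(C)/C2=C/CC(Br)=C)c1OC | intermediate
19 | 1,2,4,5-tetramethoxy-3-{[(1S,8aS)-1,5,5-trimethyl-2-methylidene-1,2,3,5,6,7,8,8a-octahydronaphthalen-1-yl]methyl}benzene | COc1cc(OC)c(OC)c(C[C@@]2(C)[C@@H]3CCCC(C)(C)C3=CCC2=C)c1OC | intermediate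
20 | 1,2,4,5-tetramethoxy-3-{[(1R,2S,8aS)-1,2,5,5-tetramethyl-1,2,3,5,6,7,8,8a-octahydronaphthalen-1-yl]methyl}benzene | COc1cc(OC)c(OC)c(C[C@@]2(C)[C@@H]3CCCC(C)(C)C3=CC[C@@H]2C)c1OC | intermediate
21 | 2,5-dimethoxy-3-{[(1R,2S,8aS)-1,2,5,5-tetramethyl-1,2,3,5,6,7,8,8a-octahydronaphthalen-1-yl]methyl}cyclohexa-2,5-diene-1,4-dione | COC1=CC(=O)C(OC)=C(C[C@@]2(C)[C@@H]3CCCC(C)(C)C3=CC[C@@H]2C)C1=O | intermediate
22 | 2-hydroxy-5-methoxy-3-{[(1R,2S,8aS)-1,2,5,5-tetramethyl-1,2,3,5,6,7,8,8a-octahydronaphthalen-1-yl]methyl}cyclohexa-2,5-diene-1,4-dione (CNP0348245.1) | COC1=CC(=O)C(O)=C(C[C@@]2(C)[C@@H]3CCCC(C)(C)C3=CC[C@@H]2C)C1=O | target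

## Step count and least certain steps

Total step count: 13. Longest linear sequence: 12 steps (steps 1, 2 and 4 to 13, from 1). Step 3 is a one-step side branch, and 16 is made and used within step 8.

**Step 10, the key step.** The most likely failure is reduction of the vinylpalladium by formate before it cyclises. The reactive conformer puts C9 equatorial on ring A against C7, and C9 is a fully substituted alkene carbon, so insertion may be slow. Next in likelihood are 3-exo return of the C11–palladium bond onto the new C8 methylene with ring expansion, and palladium hydride migration of the skipped alkenes that would erode C10. The fallback sets out from 18 and comes back at 19. It is a tin hydride-mediated vinyl radical cyclisation (Bu3SnH added slowly, AIBN, PhH, 80 °C): the C8 radical adds 6-exo to C9, and the benzylic C11 radical is then reduced by the tin hydride. It involves no palladium hydride and makes no compound outside the list (entry F0).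

**Step 4.** The likely failure is poor or reversed facial discrimination, because the aldehyde is an α-branched enal next to a quaternary carbon. The fallback sets out from 4 and comes back at 8. A Barbier reaction with 5 and zinc dust (THF/aq. NH4Cl) would give racemic 3-bromo-1-(6,6-dimethylcyclohex-1-en-1-yl)but-3-en-1-ol F1. Dess–Martin oxidation would give 3-bromo-1-(6,6-dimethylcyclohex-1-en-1-yl)but-3-en-1-one F2. Corey–Bakshi–Shibata reduction with the (S)-2-methyl oxazaborolidine and catecholborane at −78 °C, with the cyclohexenyl group as the large substituent, should then give the R alcohol.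

**Step 6.** The likely failures are base-induced loss of HBr from the 2-bromoallyl group, and leakage through the transition state with C7 on the C4 side, which would give the Z alkene with the opposite C10. The fallback sets out from 8 and comes back at 13. A Johnson orthoester Claisen rearrangement (EtC(OEt)3, EtCO2H cat., xylene, 135 °C) uses no strong base and should give ethyl 2-[(1S,2E)-2-(3-bromobut-3-en-1-ylidene)-3,3-dimethylcyclohexyl]propanoate F3, which LiAlH4 reduces to 13. A Z isomer, if formed, is a separable diastereomer and cannot cyclise in step 10.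

**Step 11.** The likely failures are insufficient facial discrimination, if the aryl group folds over the face anti to the C9 methyl, and slow uptake at an alkene next to a quaternary carbon, which gives time for migration of the exocyclic alkene into ring B. The fallback sets out from 19 and comes back at 20. Hydroboration with the bulky 9-BBN and then NaOH/H2O2 should give [(1S,2S,8aS)-1,5,5-trimethyl-1-[(2,3,5,6-tetramethoxyphenyl)methyl]-1,2,3,5,6,7,8,8a-octahydronaphthalen-2-yl]methanol F4. TsCl/pyridine gives its 4-methylbenzenesulfonate F5, and LiBHEt3 removes the sulfonate to leave the C8 methyl.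

**Step 13.** The likely failure is loss of regiocontrol, through attack at the less hindered C5' or hydrolysis of both ethers. The fallback sets out from 21 and comes back at 22. Exhaustive hydrolysis (NaOH, aq. dioxane, 60 °C, then HCl) would give 2,5-dihydroxy-3-{[(1R,2S,8aS)-1,2,5,5-tetramethyl-1,2,3,5,6,7,8,8a-octahydronaphthalen-1-yl]methyl}cyclohexa-2,5-diene-1,4-dione F6. One equivalent of Me3SiCHN2 in MeOH/PhMe at 0 °C should then methylate the unflanked C5' hydroxyl in preference to the C2' hydroxyl, which is shielded by C11.

## Further compounds

F0 | step 10 | none | none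
F1 | step 4 | 3-bromo-1-(6,6-dimethylcyclohex-1-en-1-yl)but-3-en-1-ol (racemic) | OC(CC(Br)=C)C1=CCCCC1(C)C
F2 | step 4 | 3-bromo-1-(6,6-dimethylcyclohex-1-en-1-yl)but-3-en-1-one | O=C(CC(Br)=C)C1=CCCCC1(C)C
F3 | step 6 | ethyl 2-[(1S,2E)-2-(3-bromobut-3-en-1-ylidene)-3,3-dimethylcyclohexyl]propanoate (C9 epimers) | CCOC(=O)C(C)[C@@H]1CCCC(C)(C)/C1=C/CC(Br)=C
F4 | step 11 | [(1S,2S,8aS)-1,5,5-trimethyl-1-[(2,3,5,6-tetramethoxyphenyl)methyl]-1,2,3,5,6,7,8,8a-octahydronaphthalen-2-yl]methanol | COc1cc(OC)c(OC)c(C[C@@]2(C)[C@@H]3CCCC(C)(C)C3=CC[C@@H]2CO)c1OC
F5 | step 11 | [(1S,2S,8aS)-1,5,5-trimethyl-1-[(2,3,5,6-tetramethoxyphenyl)methyl]-1,2,3,5,6,7,8,8a-octahydronaphthalen-2-yl]methyl 4-methylbenzenesulfonate | COc1cc(OC)c(OC)c(C[C@@]2(C)[C@@H]3CCCC(C)(C)C3=CC[C@@H]2COS(=O)(=O)c4ccc(C)cc4)c1OC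
F6 | step 13 | 2,5-dihydroxy-3-{[(1R,2S,8aS)-1,2,5,5-tetramethyl-1,2,3,5,6,7,8,8a-octahydronaphthalen-1-yl]methyl}cyclohexa-2,5-diene-1,4-dione | OC1=CC(=O)C(O)=C(C[C@@]2(C)[C@@H]3CCCC(C)(C)C3=CC[C@@H]2C)C1=O
A1 | alternative 1 | 1,2,4,5-tetramethoxy-3-[(2E,6E)-3,7,11-trimethyldodeca-2,6,10-trien-1-yl]benzene | COc1cc(OC)c(OC)c(C/C=C(\C)CC/C=C(\C)CCC=C(C)C)c1OC
A2 | alternative 1 | 3-(8α-hydroxydriman-11-yl)-1,2,4,5-tetramethoxybenzene | COc1cc(OC)c(OC)c(C[C@H]2[C@](C)(O)CC[C@H]3C(C)(C)CCC[C@]23C)c1OC
A3 | alternative 2 | (4S,6R)-6-(6,6-dimethylcyclohex-1-en-1-yl)-4-methyl-3-[(2,3,5,6-tetramethoxyphenyl)methyl]oxan-2-one (C9 epimers) | O=C1O[C@@H](C2=CCCCC2(C)C)C[C@H](C)C1Cc3c(OC)c(OC)cc(OC)c3OC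
A4 | alternative 2 | (1S,2S,8aR)-2,5,5-trimethyl-1-[(2,3,5,6-tetramethoxyphenyl)methyl]-1,2,3,5,6,7,8,8a-octahydronaphthalene-1-carboxylic acid | COc1cc(OC)c(OC)c(C[C@@]2(C(=O)O)[C@@H]3CCCC(C)(C)C3=CC[C@@H]2C)c1OC
A5 | alternative 3 | 4-hydroxy-4-(methoxyethynyl)-3-(propan-2-yloxy)-2-{[(1R,2S,8aS)-1,2,5,5-tetramethyl-1,2,3,5,6,7,8,8a-octahydronaphthalen-1-yl]methyl}cyclobut-2-en-1-one (C4 epimers) | O=C1C(C[C@@]2(C)[C@@H]3CCCC(C)(C)C3=CC[C@@H]2C)=C(OC(C)C)C1(O)C#COC
A6 | alternative 3 | 5-methoxy-2-(propan-2-yloxy)-3-{[(1R,2S,8aS)-1,2,5,5-tetramethyl-1,2,3,5,6,7,8,8a-octahydronaphthalen-1-yl]methyl}cyclohexa-2,5-diene-1,4-dione | COC1=CC(=O)C(OC(C)C)=C(C[C@@]2(C)[C@@H]3CCCC(C)(C)C3=CC[C@@H]2C)C1=O
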